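**Assumptions (chemistry).** All four stereocentres of the target are read as R. Both rings use benzoate numbering: C1 carries the carboxyl carbon, C2 and C4 the oxygens, C6 the side chain. Only stoichiometric in-flask intermediates (Grignard reagent, iminium salt, acid chloride) are numbered; catalytic organopalladium and organogold species are not.

## The problem

Hansforester I (23) is a linear chain of four building blocks joined by three ester bonds and ending in a free carboxylic acid. The blocks are a ring B resorcylate, an (R)-3-hydroxybutanoate, a ring A resorcylate whose 2-hydroxypropyl side chain carries the preceding unit, and a terminal (R)-3-hydroxybutanoic acid. No ring has to be closed. The difficulty lies in the two aryl esters, each of which joins a secondary alcohol to a benzoate carbon flanked by an oxygen at C2 and a carbon chain at C6. The four stereocentres are isolated methyl carbinols, too far apart to control one another, so each must be bought as a chiral building block and then left untouched. The molecule tolerates little: both hydroxybutanoate units are β-acyloxy esters that give crotonates under base, and the ring B side chain is a β-hydroxy ketone that can dehydrate or close onto the neighbouring ester as an isocoumarin. A free hydroxyl on the ring A side chain would attack the ring A ester and form a six-membered lactone of the 6-hydroxymellein type. The feature that opens the key step is that the ring A carboxyl carbon is a single carbon on C1, between C2–O and the C6 chain. That is the position at which a 3,5-dioxygenated alkylbenzene is iodinated, so a C1–I bond can stand in for the carboxyl group until carbon monoxide and the last alcohol arrive together.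

## Retrosynthesis

**Protecting groups.** Target 23 is traced back to its desilylated pentabenzyl derivative 22 and to the fully protected compound 21. Only O–benzyl and O–silyl bonds are cut. Benzyl is chosen for the four phenols and the terminal acid because one neutral hydrogenolysis removes all five, so the finished polyester never meets acid or base. The ring B carbinol is a tert-butyldimethylsilyl ether because it must stay inert towards gold and palladium catalysts; it is removed with acidic fluoride before the hydrogenolysis.

**Ring A carboxyl carbon (key cut).** In 21 the bonds ring A C1–carbonyl and carbonyl–O are cut together. This leads to aryl iodide 20, carbon monoxide and benzyl (R)-3-hydroxybutanoate 15. Cutting only the carbonyl–O bond would require acylation by a 2,6-disubstituted benzoic acid and an acid precursor that is prone to lactonisation. The chosen cut removes the whole terminal unit, replaces the crowded acyl donor by an aroylpalladium species, and asks of the forward reaction only that the added alcohol is the sole nucleophile that captures it.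

**Central aliphatic ester.** Iodide 20 is cut at the one unhindered ester, between the carboxyl group of the internal hydroxybutanoate and the ring A carbinol. This gives acid 19 and iodo alcohol 6, two halves of similar size. The esterification must come before the carbonylation so that no free hydroxyl sits beside the iodide, and it must activate a β-aroyloxy acid without eliminating the aroyloxy group.

**Ring A half.** Iodo alcohol 6 comes from alcohol 5 by cutting the C1–I bond. Alcohol 5 comes from cutting the ring C6–CH2 bond, which leads to arylmagnesium bromide 4 (from bromide 2) and (R)-propylene oxide 3. Bromide 2 is the dibenzyl ether of 5-bromoresorcinol 1. The epoxide supplies the stereocentre unchanged; the forward iodination must go ortho to the chain and not between the two ethers.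

**Ring B ketone and acid.** Acid 19 comes from allyl ester 18, and the ketone of 18 from the alkyne of 17. A 2-(2-oxoalkyl)benzoic acid cannot be activated without closing to an isocoumarin, so the ketone is carried as an alkyne until the hindered ester exists. That ester then directs the hydration to the carbon one removed from the ring.

**Ring B aryl ester.** Ester 17 is cut at the carbonyl–O bond into aroyl chloride 16 (from acid 12) and allyl (R)-3-hydroxybutanoate 14. A second carbonylation is not used here, because an ortho alkyne or enolisable ketone would intercept the aroylpalladium species. The slim alkynyl group leaves the carbonyl accessible to classical acylation. The allyl ester is chosen because it can be removed under neutral conditions in the presence of benzyl and silyl ethers.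

**Ring B carbon framework.** Acid 12 comes from aldehyde 11, which is cut at the aryl–alkynyl bond into bromo aldehyde 8 and silylated alkyne 10 (from (R)-pent-4-yn-2-ol 9). Aldehyde 8 is reached through iminium salt 7 by formylation of the same bromide 2 that serves ring A, so both rings start from 1.

**Hydroxybutanoate units.** Esters 14 and 15 both come from methyl (R)-3-hydroxybutanoate 13 by exchange of the ester alkyl group, with the stereocentre untouched.

## Roads not taken

**Alternative 1:** Ring A is built, not bought. The bonds C1–C6 and C3–C4 are cut, leading to acetoacetate A2 and enoate A3. In the forward direction KOtBu would bring about Michael addition and then Claisen closure to cyclohexane-1,3-dione A1, to be aromatised later.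
- Merits: the ester to the last chiral alcohol is made as an easy acetoacetate, no hindered benzoate is ever acylated, no palladium or CO is needed, and the ring substitution pattern is fixed by the annulation.
- Weak points: the strong base excludes β-acyloxy esters, so the terminal acid must travel as a silyl ether of a 1,3-diol and be oxidised in two steps at the end. The dione needs a separate dehydrogenation and phenol protection. The ring A side-chain hydroxyl must be freed next to the C1 ester before it can be acylated, the situation in which the six-membered lactone forms. Two stereocentres are made only to be destroyed.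
- Comparison: it is cheaper in reagents and free of the iodination question, but clearly longer after its key step and weakest exactly where the chosen plan is safe, namely the order of acylation at the ring A side chain.

**Alternative 2:** Ring B is cut at its ester C–O bond and at C1–C6. Heating dioxinone A5 with alcohol A6 would give an acylketene that the alcohol traps. Cs2CO3 would then close the triketo ester by aldol condensation to resorcylate A4.
- Merits: the ring B ester forms from an unhindered, neutral acyl donor, and the ring B phenols never need protection. For this one bond it is as good as or better than the acid chloride acylation of step 10.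
- Weak points: A6 already contains the ring A ester, so the ring A problem is untouched. A5 needs several C-acylations. The carbonate step is run with two β-acyloxy esters present. The side-chain ketone must be a dioxolane to keep the aldol on course, and its acidic removal comes late.
- Comparison: the chosen plan sets against it a four-step access to the ring B acid from the bromide 2 that both rings share, and no basic step once both hydroxybutanoates are in place.

**Alternative 3:** Ring A is cut across C1–C2 and C5–C6. Ynoate A8 and diene A9 would undergo [4+2] cycloaddition, and loss of isobutene from the bicyclic adduct would give resorcylate A7 with free ring A phenols.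
- Merits: it is the most convergent road. The ring A ester is made as an unhindered alkynoate, regiochemistry follows from the polarisation of the diene, and neither CO nor an iodination is needed. In these respects it equals or surpasses the chosen plan.
- Weak points: a 3-alkyl-substituted ynoate is a sluggish dienophile, so long heating well above 150 °C is expected with both β-acyloxy esters, the silyl ether and the enolisable ring B ketone present. The diene is moisture-sensitive and may silylate that ketone.
- Comparison: the chosen plan sets against it a reaction temperature of 80 °C and a reaction class with direct precedent on crowded resorcylate iodides.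

Key step: step 14

## Route

Step 1
Reactants: 1 5-bromoresorcinol
Product: 2 1,3-bis(benzyloxy)-5-bromobenzene
Conditions: BnBr (2.2 equiv), K2CO3, DMF, rt
Reagents that add atoms: benzyl bromide, BrCc1ccccc1
Why: Williamson ether synthesis; both phenols are alkylated under carbonate base and the aryl bromide is inert.

Step 2
Reactants: 2 1,3-bis(benzyloxy)-5-bromobenzene; 3 (R)-propylene oxide
Product: 5 (R)-1-[3,5-bis(benzyloxy)phenyl]propan-2-ol, via arylmagnesium bromide 4 (not isolated)
Conditions: Mg, THF, reflux; then CuI (10 mol%), 3, −30 → 0 °C; aq. NH4Cl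
Reagents that add atoms: magnesium, [Mg] (held in intermediate 4 only, not in 5)
Why: Copper-catalysed SN2 opening of a terminal epoxide by an aryl Grignard reagent at the unsubstituted carbon; the stereocentre of 3 is not involved, so 5 should be R.

Step 3
Reactants: 5 (R)-1-[3,5-bis(benzyloxy)phenyl]propan-2-ol
Product: 6 (R)-1-[3,5-bis(benzyloxy)-2-iodophenyl]propan-2-ol
Conditions: NIS (1.05 equiv), MeCN, 0 °C → rt, dark
Reagents that add atoms: N-iodosuccinimide, O=C1CCC(=O)N1I
Why: Electrophilic aromatic iodination; 3,5-dialkoxy alkylbenzenes are attacked ortho to the chain and para to one ether in preference to the crowded site between the two ethers, and one equivalent at low temperature should limit di-iodination.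

Step 4
Reactants: 2 1,3-bis(benzyloxy)-5-bromobenzene
Product: 8 2,4-bis(benzyloxy)-6-bromobenzaldehyde, via iminium salt 7 (not isolated)
Conditions: POCl3 (2 equiv), DMF, 0 → 60 °C; ice-water, aq. NaOH to pH 7
Reagents that add atoms: N,N-dimethylformamide, CN(C)C=O (formyl carbon); water, O (formyl oxygen, at work-up); phosphoryl chloride, O=P(Cl)(Cl)Cl (counter-ion of intermediate 7 only)
Why: Vilsmeier–Haack formylation; the chloroiminium ion should attack next to bromine, para to one benzyloxy group and ortho to the other, as the dimethoxy analogue does, and iminium salt 7 is hydrolysed at work-up.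

Step 5
Reactants: 9 (R)-pent-4-yn-2-ol
Product: 10 (R)-tert-butyldimethyl(pent-4-yn-2-yloxy)silane
Conditions: TBSCl, imidazole, CH2Cl2, 0 °C → rt
Reagents that add atoms: tert-butyldimethylsilyl chloride, CC(C)(C)[Si](C)(C)Cl
Why: Standard silylation of a secondary alcohol; the C–O bond at the stereocentre is not broken.

Step 6
Reactants: 8 2,4-bis(benzyloxy)-6-bromobenzaldehyde; 10 (R)-tert-butyldimethyl(pent-4-yn-2-yloxy)silane
Product: 11 2,4-bis(benzyloxy)-6-[(4R)-4-(tert-butyldimethylsilyloxy)pent-1-yn-1-yl]benzaldehyde
Conditions: PdCl2(PPh3)2 (3 mol%), CuI (6 mol%), Et3N, THF, 60 °C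
Reagents that add atoms: none
Why: Sonogashira coupling; the ortho formyl group activates the otherwise electron-rich bromide towards oxidative addition, and aldehyde and silyl ether are tolerated.

Step 7
Reactants: 11 2,4-bis(benzyloxy)-6-[(4R)-4-(tert-butyldimethylsilyloxy)pent-1-yn-1-yl]benzaldehyde
Product: 12 2,4-bis(benzyloxy)-6-[(4R)-4-(tert-butyldimethylsilyloxy)pent-1-yn-1-yl]benzoic acid
Conditions: NaClO2, NaH2PO4, 2-methyl-2-butene, t-BuOH/THF/H2O, 0 °C → rt
Reagents that add atoms: sodium chlorite, [Na+].[O-]Cl=O
Why: Pinnick oxidation, selective for the aldehyde; 2-methyl-2-butene removes hypochlorous acid and so protects the alkyne and the electron-rich ring.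

Step 8
Reactants: 13 methyl (R)-3-hydroxybutanoate
Product: 14 allyl (R)-3-hydroxybutanoate
Conditions: allyl alcohol (solvent), Ti(OiPr)4 (10 mol%), 95 °C, MeOH distilled off
Reagents that add atoms: allyl alcohol, OCC=C
Why: Titanate-catalysed transesterification, a neutral method established for β-hydroxy esters that causes neither elimination nor loss of configuration.

Step 9
Reactants: 13 methyl (R)-3-hydroxybutanoate
Product: 15 benzyl (R)-3-hydroxybutanoate
Conditions: BnOH (5 equiv), Ti(OiPr)4 (10 mol%), 100 °C, MeOH distilled off
Reagents that add atoms: benzyl alcohol, OCc1ccccc1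
Why: The same titanate-catalysed transesterification as in step 8; the stereocentre is untouched.

Step 10
Reactants: 12 2,4-bis(benzyloxy)-6-[(4R)-4-(tert-butyldimethylsilyloxy)pent-1-yn-1-yl]benzoic acid; 14 allyl (R)-3-hydroxybutanoate
Product: 17 allyl (3R)-3-({2,4-bis(benzyloxy)-6-[(4R)-4-(tert-butyldimethylsilyloxy)pent-1-yn-1-yl]benzoyl}oxy)butanoate, via aroyl chloride 16 (not isolated)
Conditions: 1-chloro-N,N,2-trimethylprop-1-en-1-amine, CH2Cl2, 0 °C → rt; then 14, pyridine, DMAP (10 mol%), 0 °C → rt
Reagents that add atoms: 1-chloro-N,N,2-trimethylprop-1-en-1-amine, CC(C)=C(Cl)N(C)C (chlorine of intermediate 16 only)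
Why: Acid chloride formation under neutral conditions (no HCl, so alkyne and silyl ether are safe), then DMAP-catalysed acylation; the linear alkynyl ortho group leaves the carbonyl accessible, and the carbinol C–O bond of 14 is not broken, so the centre stays R.

Step 11
Reactants: 17 allyl (3R)-3-({2,4-bis(benzyloxy)-6-[(4R)-4-(tert-butyldimethylsilyloxy)pent-1-yn-1-yl]benzoyl}oxy)butanoate
Product: 18 allyl (3R)-3-({2,4-bis(benzyloxy)-6-[(4R)-4-(tert-butyldimethylsilyloxy)-2-oxopentyl]benzoyl}oxy)butanoate
Conditions: Ph3PAuNTf2 (5 mol%), H2O (5 equiv), 1,4-dioxane, rt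
Reagents that add atoms: water, O
Why: Carbonyl-assisted gold-catalysed alkyne hydration; the ester carbonyl oxygen adds 6-endo to the gold-activated alkyne at the carbon remote from the ring, water opens the resulting benzopyrylium ion and restores the ester, so the ketone should appear one carbon from the ring; water is the only nucleophile offered, so the ester cannot be exchanged.

Step 12
Reactants: 18 allyl (3R)-3-({2,4-bis(benzyloxy)-6-[(4R)-4-(tert-butyldimethylsilyloxy)-2-oxopentyl]benzoyl}oxy)butanoate
Product: 19 (3R)-3-({2,4-bis(benzyloxy)-6-[(4R)-4-(tert-butyldimethylsilyloxy)-2-oxopentyl]benzoyl}oxy)butanoic acid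
Conditions: Pd(PPh3)4 (5 mol%), morpholine (3 equiv), THF, rt; aq. KHSO4
Reagents that add atoms: none
Why: Tsuji–Trost deallylation; zerovalent palladium ionises the allyl ester and morpholine takes up the allyl group, a neutral cleavage that spares benzyl ethers, silyl ether, ketone and the β-aroyloxy ester.

Step 13
Reactants: 19 (3R)-3-({2,4-bis(benzyloxy)-6-[(4R)-4-(tert-butyldimethylsilyloxy)-2-oxopentyl]benzoyl}oxy)butanoic acid; 6 (R)-1-[3,5-bis(benzyloxy)-2-iodophenyl]propan-2-ol
Product: 20 (2R)-1-[3,5-bis(benzyloxy)-2-iodophenyl]propan-2-yl (3R)-3-({2,4-bis(benzyloxy)-6-[(4R)-4-(tert-butyldimethylsilyloxy)-2-oxopentyl]benzoyl}oxy)butanoate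
Conditions: EDC·HCl (1.5 equiv), DMAP (0.2 equiv), CH2Cl2, 0 °C → rt
Reagents that add atoms: none
Why: Steglich esterification of an unhindered aliphatic acid with a secondary alcohol; β-acyloxy butanoic acids are coupled in this way in oligo(hydroxybutanoate) chemistry, and low temperature with catalytic DMAP should suppress β-elimination; no stereocentre is touched.

Step 14
Reactants: 20 (2R)-1-[3,5-bis(benzyloxy)-2-iodophenyl]propan-2-yl (3R)-3-({2,4-bis(benzyloxy)-6-[(4R)-4-(tert-butyldimethylsilyloxy)-2-oxopentyl]benzoyl}oxy)butanoate; 15 benzyl (R)-3-hydroxybutanoate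
Product: 21 (2R)-4-(benzyloxy)-4-oxobutan-2-yl 2,4-bis(benzyloxy)-6-{(2R)-2-[((3R)-3-{[2,4-bis(benzyloxy)-6-((4R)-4-(tert-butyldimethylsilyloxy)-2-oxopentyl)benzoyl]oxy}butanoyl)oxy]propyl}benzoate (fully protected target)
Conditions: Pd(OAc)2 (10 mol%), Xantphos (12 mol%), CO (1 atm), 15 (4 equiv), iPr2NEt (3 equiv), DMAP (20 mol%), toluene, 80 °C
Reagents that add atoms: carbon monoxide, [C-]#[O+]
Why: This is a Heck-type alkoxycarbonylation of an aryl iodide, known at atmospheric CO pressure with Xantphos and known in ring-forming versions that join secondary alcohols to 2,6-disubstituted resorcylate iodides. Pd(OAc)2 is reduced in the flask to zerovalent palladium, which inserts into the C1–I bond of ring A; CO then inserts to give an aroylpalladium iodide, a step that relieves crowding between the metal and the two ortho groups. Alcohol 15 cleaves the aroyl–palladium bond, either directly or through the N-aroylpyridinium ion formed with DMAP, and iPr2NEt takes up HI and returns zerovalent palladium. Two skeletal bonds form (ring A C1–carbonyl and carbonyl–O), no ring closes and no stereocentre is created; the carbinol C–O bond of 15 is not broken, so its R configuration is carried into 21. The selectivity required is capture of the aroylpalladium species by 15 alone. It is secured because 20 has no free hydroxyl group (side-chain oxygen acylated, ring B carbinol silylated), because 15 is present in fourfold excess under dry conditions, and because the only stoichiometric base is a hindered tertiary amine in toluene, too weak to start E1cB loss of the β-aroyloxy groups or enol lactonisation of the ring B keto ester. Since the ring A side-chain oxygen already carries its acyl group, no six-membered lactone can form.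

Step 15
Reactants: 21 fully protected target (as named in step 14)
Product: 22 (2R)-4-(benzyloxy)-4-oxobutan-2-yl 2,4-bis(benzyloxy)-6-{(2R)-2-[((3R)-3-{[2,4-bis(benzyloxy)-6-((4R)-4-hydroxy-2-oxopentyl)benzoyl]oxy}butanoyl)oxy]propyl}benzoate
Conditions: HF·pyridine, pyridine/THF, 0 °C → rt
Reagents that add atoms: none
Why: Desilylation with buffered HF, an acidic and not a basic fluoride source, so the β-acyloxy esters and the newly freed β-hydroxy ketone are not exposed to base.

Step 16
Reactants: 22 pentabenzyl compound (as named in step 15)
Product: 23 hansforester I, (3R)-3-[(2,4-dihydroxy-6-{(2R)-2-[((3R)-3-{[2,4-dihydroxy-6-((4R)-4-hydroxy-2-oxopentyl)benzoyl]oxy}butanoyl)oxy]propyl}benzoyl)oxy]butanoic acid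
Conditions: H2 (1 atm), 10% Pd/C, EtOAc/THF, rt
Reagents that add atoms: none
Why: Catalytic hydrogenolysis of four aryl benzyl ethers and the benzyl ester in one neutral operation; the aliphatic ketone, the esters and the homobenzylic C–O bond should be inert to Pd/C at one atmosphere.

## Compound list

1 | 5-bromoresorcinol | Oc1cc(O)cc(Br)c1 | starting material
2 | 1,3-bis(benzyloxy)-5-bromobenzene | Brc1cc(OCc2ccccc2)cc(OCc2ccccc2)c1 | intermediate
3 | (R)-propylene oxide | C[C@@H]1CO1 | starting material
4 | [3,5-bis(benzyloxy)phenyl]magnesium bromide | Br[Mg]c1cc(OCc2ccccc2)cc(OCc2ccccc2)c1 | intermediate (not isolated)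
5 | (R)-1-[3,5-bis(benzyloxy)phenyl]propan-2-ol | C[C@H](Cc1cc(OCc2ccccc2)cc(OCc2ccccc2)c1)O | intermediate
6 | (R)-1-[3,5-bis(benzyloxy)-2-iodophenyl]propan-2-ol | C[C@H](Cc1cc(OCc2ccccc2)cc(OCc2ccccc2)c1I)O | intermediate
7 | N-{[2,4-bis(benzyloxy)-6-bromophenyl]methylidene}-N-methylmethanaminium dichlorophosphate | C[N+](C)=Cc1c(OCc2ccccc2)cc(OCc2ccccc2)cc1Br.[O-]P(Cl)(Cl)=O | intermediate (not isolated)
8 | 2,4-bis(benzyloxy)-6-bromobenzaldehyde | O=Cc1c(OCc2ccccc2)cc(OCc2ccccc2)cc1Br | intermediate
9 | (R)-pent-4-yn-2-ol | C#CC[C@@H](C)O | starting material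
10 | (R)-tert-butyldimethyl(pent-4-yn-2-yloxy)silane | C#CC[C@@H](C)O[Si](C)(C)C(C)(C)C | intermediate
11 | 2,4-bis(benzyloxy)-6-[(4R)-4-(tert-butyldimethylsilyloxy)pent-1-yn-1-yl]benzaldehyde | O=Cc1c(OCc2ccccc2)cc(OCc2ccccc2)cc1C#CC[C@@H](C)O[Si](C)(C)C(C)(C)C | intermediate
12 | 2,4-bis(benzyloxy)-6-[(4R)-4-(tert-butyldimethylsilyloxy)pent-1-yn-1-yl]benzoic acid | OC(=O)c1c(OCc2ccccc2)cc(OCc2ccccc2)cc1C#CC[C@@H](C)O[Si](C)(C)C(C)(C)C | intermediate
13 | methyl (R)-3-hydroxybutanoate | COC(=O)C[C@@H](C)O | starting material
14 | allyl (R)-3-hydroxybutanoate | C=CCOC(=O)C[C@@H](C)O | intermediate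
15 | benzyl (R)-3-hydroxybutanoate | O[C@H](C)CC(=O)OCc1ccccc1 | intermediate
16 | 2,4-bis(benzyloxy)-6-[(4R)-4-(tert-butyldimethylsilyloxy)pent-1-yn-1-yl]benzoyl chloride | ClC(=O)c1c(OCc2ccccc2)cc(OCc2ccccc2)cc1C#CC[C@@H](C)O[Si](C)(C)C(C)(C)C | intermediate (not isolated)
17 | allyl (3R)-3-({2,4-bis(benzyloxy)-6-[(4R)-4-(tert-butyldimethylsilyloxy)pent-1-yn-1-yl]benzoyl}oxy)butanoate | C=CCOC(=O)C[C@@H](C)OC(=O)c1c(OCc2ccccc2)cc(OCc2ccccc2)cc1C#CC[C@@H](C)O[Si](C)(C)C(C)(C)C | intermediate
18 | allyl (3R)-3-({2,4-bis(benzyloxy)-6-[(4R)-4-(tert-butyldimethylsilyloxy)-2-oxopentyl]benzoyl}oxy)butanoate | C=CCOC(=O)C[C@@H](C)OC(=O)c1c(OCc2ccccc2)cc(OCc2ccccc2)cc1CC(=O)C[C@@H](C)O[Si](C)(C)C(C)(C)C | intermediate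
19 | (3R)-3-({2,4-bis(benzyloxy)-6-[(4R)-4-(tert-butyldimethylsilyloxy)-2-oxopentyl]benzoyl}oxy)butanoic acid | OC(=O)C[C@@H](C)OC(=O)c1c(OCc2ccccc2)cc(OCc2ccccc2)cc1CC(=O)C[C@@H](C)O[Si](C)(C)C(C)(C)C | intermediate
20 | (2R)-1-[3,5-bis(benzyloxy)-2-iodophenyl]propan-2-yl (3R)-3-({2,4-bis(benzyloxy)-6-[(4R)-4-(tert-butyldimethylsilyloxy)-2-oxopentyl]benzoyl}oxy)butanoate | C[C@H](Cc1cc(OCc2ccccc2)cc(OCc2ccccc2)c1I)OC(=O)C[C@@H](C)OC(=O)c1c(OCc2ccccc2)cc(OCc2ccccc2)cc1CC(=O)C[C@@H](C)O[Si](C)(C)C(C)(C)C | intermediate
21 | fully protected target: ring A benzoate of benzyl (R)-3-hydroxybutanoate, four phenols as benzyl ethers, ring B carbinol as tert-butyldimethylsilyl ether | C[C@H](Cc1cc(OCc2ccccc2)cc(OCc2ccccc2)c1C(=O)O[C@H](C)CC(=O)OCc1ccccc1)OC(=O)C[C@@H](C)OC(=O)c1c(OCc2ccccc2)cc(OCc2ccccc2)cc1CC(=O)C[C@@H](C)O[Si](C)(C)C(C)(C)C | intermediate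
22 | desilylated pentabenzyl compound (21 with free (4R)-4-hydroxy-2-oxopentyl chain) | C[C@H](Cc1cc(OCc2ccccc2)cc(OCc2ccccc2)c1C(=O)O[C@H](C)CC(=O)OCc1ccccc1)OC(=O)C[C@@H](C)OC(=O)c1c(OCc2ccccc2)cc(OCc2ccccc2)cc1CC(=O)C[C@@H](C)O | intermediate
23 | hansforester I | C[C@H](Cc1cc(O)cc(O)c1C(=O)O[C@H](C)CC(=O)O)OC(=O)C[C@@H](C)OC(=O)c1c(O)cc(O)cc1CC(=O)C[C@@H](C)O | target

## Step count and least certain steps

Total step count: 16. Longest linear sequence: 11 steps (steps 1, 4, 6, 7, 10, 11, 12, 13, 14, 15, 16, from 5-bromoresorcinol).

**Step 14 (key step).** The crowded aroylpalladium species may be cleaved too slowly by a secondary alcohol. Reduction of the C–I bond could then take over, with hydride coming from β-hydride elimination of a palladium alkoxide of 15, or the long heating with amine could start β-elimination at the acyloxy esters. Fallback: starting from 20, hydroxycarbonylation with water as the small nucleophile (Pd(OAc)2, Xantphos, CO, H2O, Et3N, dioxane, 70 °C) should give the ring A benzoic acid F1. Mitsunobu esterification of F1 (PPh3, DIAD, toluene, 0 °C → rt) with benzyl (S)-3-hydroxybutanoate F2, made from methyl (S)-3-hydroxybutanoate as in step 9, activates the alcohol and not the hindered acid, inverts the carbinol, and returns to the route at 21.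

**Step 11.** The regiochemistry may leak through 5-exo participation of the ester or unassisted hydration at the ring-bound carbon. The cationic benzopyrylium intermediate may lose its secondary alkyl group and end as an enol lactone, or adventitious acid may remove the silyl group. Fallback: starting from 12, AgOTf-catalysed 6-endo cycloisomerisation of the alkynyl acid should give 6,8-bis(benzyloxy)-3-[(2R)-2-(tert-butyldimethylsilyloxy)propyl]isocoumarin F3. Hydrolysis with LiOH in aqueous THF and careful acidification should give 2,4-bis(benzyloxy)-6-[(4R)-4-(tert-butyldimethylsilyloxy)-2-oxopentyl]benzoic acid F4. This is used at once in a Mitsunobu esterification with allyl (S)-3-hydroxybutanoate F5, made from methyl (S)-3-hydroxybutanoate as in step 8; it proceeds with inversion and returns to the route at 18.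

**Step 10.** The activated ortho-alkynyl aroyl species may cyclise onto the alkyne, or acylation of the β-hydroxy ester may be slow enough for elimination to compete. Fallback: the order of events is reversed. Starting from 8, Pinnick oxidation gives 2,4-bis(benzyloxy)-6-bromobenzoic acid F6. Oxalyl chloride with catalytic DMF gives the robust 2,4-bis(benzyloxy)-6-bromobenzoyl chloride F7, and acylation of 14 (pyridine, DMAP) gives allyl (3R)-3-{[2,4-bis(benzyloxy)-6-bromobenzoyl]oxy}butanoate F8. Sonogashira coupling of F8 with 10 under the conditions of step 6 returns to the route at 17; triethylamine is a poor acceptor for an allyl group, so the allyl ester is expected to hold, though this is the uncertain point of the fallback.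

**Step 13.** Activation of the β-aroyloxy acid may lead to loss of the aroyloxy group by E1cB elimination, giving a crotonate in place of the ester. Fallback: the alcohol is activated, not the acid. Starting from 2, the sequence of steps 2 and 3 run with (S)-propylene oxide gives (S)-1-[3,5-bis(benzyloxy)phenyl]propan-2-ol F9 and then (S)-1-[3,5-bis(benzyloxy)-2-iodophenyl]propan-2-ol F10. Mitsunobu esterification of 19 with F10 (PPh3, DIAD, toluene, 0 °C) inverts the carbinol and returns to the route at 20.

## Further compounds

F1 | step 14 | 2,4-bis(benzyloxy)-6-{(2R)-2-[((3R)-3-{[2,4-bis(benzyloxy)-6-((4R)-4-(tert-butyldimethylsilyloxy)-2-oxopentyl)benzoyl]oxy}butanoyl)oxy]propyl}benzoic acid | C[C@H](Cc1cc(OCc2ccccc2)cc(OCc2ccccc2)c1C(=O)O)OC(=O)C[C@@H](C)OC(=O)c1c(OCc2ccccc2)cc(OCc2ccccc2)cc1CC(=O)C[C@@H](C)O[Si](C)(C)C(C)(C)C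
F2 | step 14 | benzyl (S)-3-hydroxybutanoate | O[C@@H](C)CC(=O)OCc1ccccc1
F3 | step 11 | 6,8-bis(benzyloxy)-3-[(2R)-2-(tert-butyldimethylsilyloxy)propyl]-1H-isochromen-1-one | O=C1OC(C[C@@H](C)O[Si](C)(C)C(C)(C)C)=Cc2cc(OCc3ccccc3)cc(OCc3ccccc3)c12
F4 | step 11 | 2,4-bis(benzyloxy)-6-[(4R)-4-(tert-butyldimethylsilyloxy)-2-oxopentyl]benzoic acid | OC(=O)c1c(OCc2ccccc2)cc(OCc2ccccc2)cc1CC(=O)C[C@@H](C)O[Si](C)(C)C(C)(C)C
F5 | step 11 | allyl (S)-3-hydroxybutanoate | C=CCOC(=O)C[C@H](C)O
F6 | step 10 | 2,4-bis(benzyloxy)-6-bromobenzoic acid | OC(=O)c1c(OCc2ccccc2)cc(OCc2ccccc2)cc1Br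
F7 | step 10 | 2,4-bis(benzyloxy)-6-bromobenzoyl chloride | ClC(=O)c1c(OCc2ccccc2)cc(OCc2ccccc2)cc1Br
F8 | step 10 | allyl (3R)-3-{[2,4-bis(benzyloxy)-6-bromobenzoyl]oxy}butanoate | C=CCOC(=O)C[C@@H](C)OC(=O)c1c(OCc2ccccc2)cc(OCc2ccccc2)cc1Br
F9 | step 13 | (S)-1-[3,5-bis(benzyloxy)phenyl]propan-2-ol | C[C@@H](Cc1cc(OCc2ccccc2)cc(OCc2ccccc2)c1)O
F10 | step 13 | (S)-1-[3,5-bis(benzyloxy)-2-iodophenyl]propan-2-ol | C[C@@H](Cc1cc(OCc2ccccc2)cc(OCc2ccccc2)c1I)O
A1 | alternative 1 | (2R)-4-(tert-butyldiphenylsilyloxy)butan-2-yl 6-[(2R)-2-(tert-butyldimethylsilyloxy)propyl]-2,4-dioxocyclohexane-1-carboxylate | O=C1CC(=O)C(C(=O)O[C@H](C)CCO[Si](c2ccccc2)(c2ccccc2)C(C)(C)C)C(C[C@@H](C)O[Si](C)(C)C(C)(C)C)C1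
A2 | alternative 1 | (2R)-4-(tert-butyldiphenylsilyloxy)butan-2-yl 3-oxobutanoate | CC(=O)CC(=O)O[C@H](C)CCO[Si](c1ccccc1)(c1ccccc1)C(C)(C)C
A3 | alternative 1 | methyl (2E,5R)-5-(tert-butyldimethylsilyloxy)hex-2-enoate | COC(=O)/C=C/C[C@@H](C)O[Si](C)(C)C(C)(C)C
A4 | alternative 2 | protected target with ring B formed, ring B phenols free and side-chain ketone as 1,3-dioxolane | C[C@H](Cc1cc(OCc2ccccc2)cc(OCc2ccccc2)c1C(=O)O[C@H](C)CC(=O)OCc1ccccc1)OC(=O)C[C@@H](C)OC(=O)c1c(O)cc(O)cc1CC1(C[C@@H](C)O[Si](C)(C)C(C)(C)C)OCCO1
A5 | alternative 2 | 6-(5-{2-[(2R)-2-(tert-butyldimethylsilyloxy)propyl]-1,3-dioxolan-2-yl}-2,4-dioxopentyl)-2,2-dimethyl-4H-1,3-dioxin-4-one | CC1(C)OC(=O)C=C(CC(=O)CC(=O)CC2(C[C@@H](C)O[Si](C)(C)C(C)(C)C)OCCO2)O1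
A6 | alternative 2 | (2R)-1-[3,5-bis(benzyloxy)-2-({[(2R)-4-(benzyloxy)-4-oxobutan-2-yl]oxy}carbonyl)phenyl]propan-2-yl (3R)-3-hydroxybutanoate | C[C@H](Cc1cc(OCc2ccccc2)cc(OCc2ccccc2)c1C(=O)O[C@H](C)CC(=O)OCc1ccccc1)OC(=O)C[C@@H](C)O
A7 | alternative 3 | protected target with ring A formed and ring A phenols free | C[C@H](Cc1cc(O)cc(O)c1C(=O)O[C@H](C)CC(=O)OCc1ccccc1)OC(=O)C[C@@H](C)OC(=O)c1c(OCc2ccccc2)cc(OCc2ccccc2)cc1CC(=O)C[C@@H](C)O[Si](C)(C)C(C)(C)C
A8 | alternative 3 | (2R)-4-(benzyloxy)-4-oxobutan-2-yl (5R)-5-[((3R)-3-{[2,4-bis(benzyloxy)-6-((4R)-4-(tert-butyldimethylsilyloxy)-2-oxopentyl)benzoyl]oxy}butanoyl)oxy]hex-2-ynoate | C[C@H](CC#CC(=O)O[C@H](C)CC(=O)OCc1ccccc1)OC(=O)C[C@@H](C)OC(=O)c1c(OCc2ccccc2)cc(OCc2ccccc2)cc1CC(=O)C[C@@H](C)O[Si](C)(C)C(C)(C)C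
A9 | alternative 3 | 5,5-dimethyl-1,3-bis(trimethylsilyloxy)cyclohexa-1,3-diene | C[Si](C)(C)OC1=CC(O[Si](C)(C)C)=CC(C)(C)C1
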